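**Retrosynthetic overview**

1. Cespitularin K ⇐ acetylation of the C6 alcohol ⇐ ring B by the base-induced γ-ylidenebutenolide → cyclopent-4-ene-1,3-dione rearrangement (C9–C18 bond) of a ring-A-fused butenolide macrocycle.
2. Key step: iron-hydride HAT converts an isopropenyl group into the tertiary C15 radical, which closes the 12-membered ring by Giese addition to the butenolide β-carbon (C15–C11, quaternary centre); the lactone enolate so formed closes ring A by aldol onto the C13 aldehyde.
3. Cyclisation precursor ⇐ tandem Sonogashira/lactonisation of a terminal enyne with (Z)-3-iodoacrylic acid ⇐ boron aldol (C5–C6, sets C6) of a methyl ketone with (E)-3-methylpent-2-en-4-ynal.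
4. The methyl ketone (C1 stereocentre, isopropenyl group, masked C13 aldehyde) ⇐ ozonolysis of (R)-limonene ⇐ catalytic asymmetric Diels–Alder of isoprene with methyl vinyl ketone, then Wittig; the C4 ketone is methylenated only after the radical step.
5. Ring order: 12-membered ring and ring A together (step 8), then ring B (step 11).

Atom labels used below follow the target: C1 (ring-fusion CH), C2, C3, C4 (=C20H2), C5, C6 (OAc), C7=C8 (C19 methyl), C9, C10 (C=O), C11=C12, C13, C14, C15 (gem-dimethyl), C18 (C=O).

Assumption: C9 (acidic methine between two carbonyls) is taken to be the thermodynamically preferred epimer in the natural product and is set by equilibration.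
Assumption: the (S)-oxazaborolidinium catalyst gives the R adduct in step 1 and (+)-Ipc2BCl gives the 8S aldol in step 5; the mirror-image reagent is used if the sense proves opposite.
Assumption: 7 (pure E isomer) and 13 are purchased.

**Route**

Step 1
Reactants: 1 isoprene; 2 methyl vinyl ketone
Product: 3 (R)-1-(4-methylcyclohex-3-en-1-yl)ethan-1-one
Conditions: (S)-o-tolyl-oxazaborolidine (20 mol %), HNTf2 (18 mol %), CH2Cl2, −78 to −40 °C
Reagents that add atoms: none
Why: Oxazaborolidinium-catalysed asymmetric Diels–Alder reaction in which the activated enone adds to isoprene with para regiochemistry and the catalyst shields one enone face, setting the ring stereocentre (future C1) as R.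

Step 2
Reactants: 3 (R)-1-(4-methylcyclohex-3-en-1-yl)ethan-1-one
Product: 4 (R)-limonene
Conditions: Ph3PCH3Br, KOt-Bu, THF, 0 °C
Reagents that add atoms: methyltriphenylphosphonium bromide, C[P+](c1ccccc1)(c1ccccc1)c1ccccc1.[Br-]
Why: Wittig methylenation of the methyl ketone gives the isopropenyl group, and because the ylide reacts faster than the hindered tertiary α-carbon enolises at 0 °C the stereocentre is retained.

Step 3
Reactants: 4 (R)-limonene
Product: 6 (5R)-7,7-dimethoxy-5-(prop-1-en-2-yl)heptan-2-one, via keto aldehyde 5 (not isolated)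
Conditions: O3 (1 equiv, Sudan red 7B end-point), CH2Cl2/MeOH, −78 °C; Me2S, rt; then TsOH·H2O (5 mol %), rt
Reagents that add atoms: ozone, [O-][O+]=O; methanol, CO
Why: Ozonolysis is faster at the electron-richer trisubstituted ring alkene than at the isopropenyl group, reductive work-up gives keto aldehyde 5 and acid-catalysed acetalisation in methanol is selective for the aldehyde, the stereocentre being untouched.

Step 4
Reactants: 7 (2E)-3-methylpent-2-en-4-yn-1-ol
Product: 8 (2E)-3-methylpent-2-en-4-ynal
Conditions: MnO2 (10 equiv), CH2Cl2, rt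
Reagents that add atoms: none
Why: MnO2 oxidation of the allylic alcohol gives the enal without touching the alkyne or the E geometry.

Step 5
Reactants: 6 (5R)-7,7-dimethoxy-5-(prop-1-en-2-yl)heptan-2-one; 8 (2E)-3-methylpent-2-en-4-ynal
Product: 10 (3R,8S,9E)-8-hydroxy-1,1-dimethoxy-10-methyl-3-(prop-1-en-2-yl)dodec-9-en-11-yn-6-one, via enol borinate 9 (not isolated)
Conditions: (+)-Ipc2BCl, Et3N, Et2O, 0 °C; then 8, −78 to −20 °C; H2O2, pH 7 buffer, MeOH
Reagents that add atoms: none
Why: Paterson boron aldol in which (+)-Ipc2BCl/Et3N enolises the methyl side regioselectively and the chiral borinate adds to the si face of the enal, setting C6 as S (about 9:1 expected, minor isomer removed by chromatography).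

Step 6
Reactants: 10 (3R,8S,9E)-8-hydroxy-1,1-dimethoxy-10-methyl-3-(prop-1-en-2-yl)dodec-9-en-11-yn-6-one
Product: 12 (3R,8S,9E)-10-methyl-6-oxo-3-(prop-1-en-2-yl)-8-(triethylsilyloxy)dodec-9-en-11-ynal, via lutidinium salt 11 (not isolated)
Conditions: TESOTf (3 equiv), 2,6-lutidine (5 equiv), CH2Cl2, −20 to 0 °C; then H2O
Reagents that add atoms: triethylsilyl trifluoromethanesulfonate, CC[Si](CC)(CC)OS(=O)(=O)C(F)(F)F; water, O
Why: The silyl triflate/2,6-lutidine pair silylates the carbinol and at the same time converts the dimethyl acetal through its N-(1-methoxyalkyl)lutidinium salt into the aldehyde on aqueous quench (known chemoselective silyl triflate–pyridine base acetal cleavage), no stereocentre being involved.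

Step 7
Reactants: 12 (3R,8S,9E)-10-methyl-6-oxo-3-(prop-1-en-2-yl)-8-(triethylsilyloxy)dodec-9-en-11-ynal; 13 (2Z)-3-iodoprop-2-enoic acid
Product: 15 (5Z)-5-[(2E,4S,9R)-2-methyl-6,11-dioxo-9-(prop-1-en-2-yl)-4-(triethylsilyloxy)undec-2-en-1-ylidene]furan-2(5H)-one, via enynoic acid 14 (not isolated)
Conditions: PdCl2(PPh3)2 (5 mol %), CuI (10 mol %), Et3N, MeCN, rt
Reagents that add atoms: none
Why: Sonogashira coupling of the terminal alkyne with the (Z)-iodoacrylic acid followed by in situ 5-exo-dig carboxylate addition (tandem coupling–lactonisation) gives the γ-ylidene butenolide, the anti addition across the alkyne fixing the Z geometry.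

Step 8
Reactants: 15 (5Z)-5-[(2E,4S,9R)-2-methyl-6,11-dioxo-9-(prop-1-en-2-yl)-4-(triethylsilyloxy)undec-2-en-1-ylidene]furan-2(5H)-one
Product: 17 tricyclic C13-hydroxy enol lactone (1R,6S,7E,9Z; C15–C11 and C12–C13 bonds formed; C4 ketone; 6-OTES; mixture at C11/C12/C13), via lactone enolate 16 (not isolated)
Conditions: Fe(acac)3 (30 mol %), PhSiH3 (2.5 equiv), EtOH/THF 1:3, 2 mM (slow addition of 15), 50 °C
Reagents that add atoms: none
Why: Proposed new method: the iron hydride formed from Fe(acac)3 and PhSiH3 transfers a hydrogen atom to the isopropenyl group (Mukaiyama-type HAT; it is the only electron-rich 1,1-disubstituted alkene present because C4 is still a ketone), the nucleophilic tertiary C15 radical closes the 12-membered ring by Giese addition to the butenolide β-carbon C11 (attack at the exocyclic C9 would need a 10-membered ring holding an E alkene), the α-acyl radical is reduced to iron enolate 16 and this closes ring A by a six-membered aldol onto the C13 aldehyde; the closest known reactions are the HAT-initiated reductive olefin coupling, its radical–polar crossover Giese/aldol annulation variant and endo radical macrocyclisation onto acrylates; C1 and C6 are untouched and the three new centres are erased in step 10.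

Step 9
Reactants: 17 tricyclic C13-hydroxy enol lactone (1R,6S,7E,9Z; C15–C11 and C12–C13 bonds formed; C4 ketone; 6-OTES; mixture at C11/C12/C13)
Product: 18 C4-methylene analogue of 17 (1R,6S,7E,9Z; C4=C20H2)
Conditions: CH2Br2, Zn, TiCl4, THF/CH2Cl2, 0 °C to rt
Reagents that add atoms: dibromomethane, BrCBr
Why: Takai–Lombardo methylenation is non-basic and selective for the ketone over the lactone, so the β-silyloxy ketone does not eliminate and the free carbinol and enol lactone survive.

Step 10
Reactants: 18 C4-methylene analogue of 17 (1R,6S,7E,9Z; C4=C20H2)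
Product: 21 ring-A-fused (Z)-γ-ylidene butenolide (1R,6S,7E,9Z; C11=C12; C4=C20H2; 6-OTES), via C13 acetate 19 (not isolated), via alkylidene lactone 20 (not isolated)
Conditions: Ac2O, Et3N, DMAP (cat.), CH2Cl2, 0 °C to rt; then DBU, MeCN, 50 °C
Reagents that add atoms: none
Why: Acetylation of the only free hydroxyl (C13) and E1cB elimination give alkylidene lactone 20, and DBU then removes the doubly allylic C11–H and reprotonates at C13 to give the fully conjugated tetrasubstituted butenolide, the C6 silyl ether being too poor a leaving group for vinylogous elimination.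

Step 11
Reactants: 21 ring-A-fused (Z)-γ-ylidene butenolide (1R,6S,7E,9Z; C11=C12; C4=C20H2; 6-OTES)
Product: 24 6-O-deacetylcespitularin K (1R,6S,9S,7E), via keto ester enolate 22 (not isolated), via sodium dionate 23 (not isolated)
Conditions: NaOMe (1.2 equiv), MeOH/THF, 0 °C; then 1 M HCl, THF, rt
Reagents that add atoms: none
Why: Methoxide opens the enol lactone to keto ester enolate 22, whose C9 carbanion closes ring B by Claisen (Dieckmann-type) acylation at C18 (the classical γ-ylidenebutenolide to cyclopent-4-ene-1,3-dione rearrangement), the acidic dionate 23 resists further base, and aqueous HCl protonates C9 and removes the silyl group, C9 settling to the assumed thermodynamic S epimer through its easily formed enol.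

Step 12
Reactants: 24 6-O-deacetylcespitularin K (1R,6S,9S,7E)
Product: 25 Cespitularin K (1R,6S,9S,7E)
Conditions: Ac2O, Sc(OTf)3 (1 mol %), MeCN, −20 °C
Reagents that add atoms: acetic anhydride, CC(=O)OC(C)=O
Why: Lewis-acid-catalysed acetylation of the secondary allylic alcohol proceeds with retention at C6 under base-free conditions, which avoids deprotonation at C9 and 1,4-elimination of the new allylic acetate.

**Compound list**

1 | isoprene | CC(=C)C=C | starting material
2 | methyl vinyl ketone | CC(=O)C=C | starting material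
3 | (R)-1-(4-methylcyclohex-3-en-1-yl)ethan-1-one | CC1=CC[C@@H](CC1)C(C)=O | intermediate
4 | (R)-limonene | CC1=CC[C@@H](CC1)C(C)=C | intermediate
5 | (3R)-6-oxo-3-(prop-1-en-2-yl)heptanal (keto aldehyde, not isolated) | O=CC[C@@H](CCC(C)=O)C(C)=C | intermediate
6 | (5R)-7,7-dimethoxy-5-(prop-1-en-2-yl)heptan-2-one | COC(OC)C[C@@H](CCC(C)=O)C(C)=C | intermediate
7 | (2E)-3-methylpent-2-en-4-yn-1-ol | OC/C=C(\C)C#C | starting material
8 | (2E)-3-methylpent-2-en-4-ynal | O=C/C=C(\C)C#C | intermediate
9 | methyl-side enol diisopinocampheylborinate of 6 (not isolated) | C=C(OB([C@H]1C[C@H]2C[C@@H]([C@@H]1C)C2(C)C)[C@H]1C[C@H]2C[C@@H]([C@@H]1C)C2(C)C)CC[C@H](CC(OC)OC)C(C)=C | intermediate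
10 | (3R,8S,9E)-8-hydroxy-1,1-dimethoxy-10-methyl-3-(prop-1-en-2-yl)dodec-9-en-11-yn-6-one | COC(OC)C[C@@H](CCC(=O)C[C@H](O)/C=C(\C)C#C)C(C)=C | intermediate
11 | N-(1-methoxyalkyl)-2,6-lutidinium triflate of the O-triethylsilyl ether of 10 (not isolated; mixture at the N,O-acetal carbon) | COC(C[C@@H](CCC(=O)C[C@H](O[Si](CC)(CC)CC)/C=C(\C)C#C)C(C)=C)[n+]1c(C)cccc1C.[O-]S(=O)(=O)C(F)(F)F | intermediate
12 | (3R,8S,9E)-10-methyl-6-oxo-3-(prop-1-en-2-yl)-8-(triethylsilyloxy)dodec-9-en-11-ynal | O=CC[C@@H](CCC(=O)C[C@H](O[Si](CC)(CC)CC)/C=C(\C)C#C)C(C)=C | intermediate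
13 | (2Z)-3-iodoprop-2-enoic acid | OC(=O)/C=C\I | starting material
14 | (2Z,6E,8S,13R)-6-methyl-10,15-dioxo-13-(prop-1-en-2-yl)-8-(triethylsilyloxy)pentadeca-2,6-dien-4-ynoic acid (not isolated) | OC(=O)/C=C\C#C/C(C)=C/[C@@H](O[Si](CC)(CC)CC)CC(=O)CC[C@H](CC=O)C(C)=C | intermediate
15 | (5Z)-5-[(2E,4S,9R)-2-methyl-6,11-dioxo-9-(prop-1-en-2-yl)-4-(triethylsilyloxy)undec-2-en-1-ylidene]furan-2(5H)-one | O=C1C=C/C(=C/C(C)=C/[C@@H](O[Si](CC)(CC)CC)CC(=O)CC[C@H](CC=O)C(C)=C)O1 | intermediate
16 | C12 lactone enolate of the 12-membered Giese adduct (C15–C11 bond formed, C13 aldehyde free; iron enolate drawn as the anion; not isolated) | [O-]C1=CC2/C(O1)=C/C(C)=C/[C@@H](O[Si](CC)(CC)CC)CC(=O)CC[C@H](CC=O)C2(C)C | intermediate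
17 | tricyclic C13-hydroxy enol lactone (1R,6S,7E,9Z; C15–C11 and C12–C13 bonds formed; C4 ketone; 6-OTES; mixture at C11/C12/C13) | O=C1O/C2=C\C(C)=C\[C@@H](O[Si](CC)(CC)CC)CC(=O)CC[C@@H]3CC(O)C1C2C3(C)C | intermediate
18 | C4-methylene analogue of 17 (1R,6S,7E,9Z; C4=C20H2) | O=C1O/C2=C\C(C)=C\[C@@H](O[Si](CC)(CC)CC)CC(=C)CC[C@@H]3CC(O)C1C2C3(C)C | intermediate
19 | C13 acetate of 18 (not isolated) | O=C1O/C2=C\C(C)=C\[C@@H](O[Si](CC)(CC)CC)CC(=C)CC[C@@H]3CC(OC(C)=O)C1C2C3(C)C | intermediate
20 | α-alkylidene enol lactone (C12=C13, C11–H; not isolated) | O=C1O/C2=C\C(C)=C\[C@@H](O[Si](CC)(CC)CC)CC(=C)CC[C@@H]3CC=C1C2C3(C)C | intermediate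
21 | ring-A-fused (Z)-γ-ylidene butenolide (1R,6S,7E,9Z; C11=C12; C4=C20H2; 6-OTES) | O=C1O/C2=C\C(C)=C\[C@@H](O[Si](CC)(CC)CC)CC(=C)CC[C@@H]3CCC1=C2C3(C)C | intermediate
22 | sodium enolate of the ring-opened methyl keto ester (C18 methyl ester on C12, C10 ketone; not isolated) | [Na+].COC(=O)C1=C2C([O-])=C/C(C)=C/[C@@H](O[Si](CC)(CC)CC)CC(=C)CC[C@H](CC1)C2(C)C | intermediate
23 | sodium dionate of 6-O-triethylsilyl-6-O-deacetylcespitularin K (not isolated) | [Na+].C=C1CC[C@@H]2CCC3=C(C([O-])=C(C3=O)/C(C)=C/[C@@H](O[Si](CC)(CC)CC)C1)C2(C)C | intermediate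
24 | 6-O-deacetylcespitularin K (1R,6S,9S,7E) | C=C1CC[C@@H]2CCC3=C(C(=O)[C@H](C3=O)/C(C)=C/[C@@H](O)C1)C2(C)C | intermediate
25 | Cespitularin K (1R,6S,9S,7E) | C=C1CC[C@@H]2CCC3=C(C(=O)[C@H](C3=O)/C(C)=C/[C@@H](OC(C)=O)C1)C2(C)C | target

**Step count and risks**

Total step count: 12. Longest linear sequence: 11 steps (steps 1–3 and 5–12, from isoprene and methyl vinyl ketone); step 4 is a one-step branch.

The three steps most likely to fail are steps 8, 10 and 11.

Step 8 can fail through radical attack at the exocyclic C9 of the ylidene butenolide, through reduction of the C15 radical before the large ring closes, or through protonation of the enolate before the aldol. The fallback moves lactone formation behind the radical step and sets out from 12. Sonogashira coupling of 12 with methyl (2Z)-3-iodoprop-2-enoate (PdCl2(PPh3)2, CuI, Et3N) gives the open-chain methyl (2Z,6E,8S,13R)-6-methyl-10,15-dioxo-13-(prop-1-en-2-yl)-8-(triethylsilyloxy)pentadeca-2,6-dien-4-ynoate F1. In F1 the enoate β-carbon is the only low-strain site for the C15 radical, since attack at the alkyne carbon would give a cyclic allene. The same Fe(acac)3/PhSiH3 Giese/aldol cascade then gives the macrocyclic alkynyl hydroxy ester F2. Hydrolysis with Me3SnOH gives the macrocyclic alkynyl hydroxy acid F3, and AgNO3-catalysed 5-exo-dig lactonisation of F3 comes back to the route at 17.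

Step 10 can stall at the alkylidene lactone because the C11–H is only weakly acidic. The fallback sets out from 20, isolated after the Et3N-mediated elimination, and replaces the carbanion pathway by a thiol hydrogen-atom shuttle (PhSH 20 mol %, AIBN, benzene, 80 °C). The thiyl radical abstracts the doubly allylic C11–H and the pentadienyl radical is re-hydrogenated at C13. This comes back to the route at 21 and makes no new compound (entry F0).

Step 11 can suffer from competing silyl or macrocycle degradation under alkoxide, or from incomplete Claisen closure in the protic medium. The fallback sets out from 21 and splits the rearrangement into two discrete reactions. Neutral methanolysis of the enol lactone (MeOH, Et3N cat., 0 °C) gives the isolated ring-opened methyl keto ester F4. Kinetically controlled Claisen closure in an aprotic medium (KHMDS 2.2 equiv, THF, −78 °C) then gives the potassium dionate of 6-O-triethylsilyl-6-O-deacetylcespitularin K F5. Aqueous HCl converts F5 into 24, where the route is rejoined.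

**Further compounds**

F1 | step 8 | methyl (2Z,6E,8S,13R)-6-methyl-10,15-dioxo-13-(prop-1-en-2-yl)-8-(triethylsilyloxy)pentadeca-2,6-dien-4-ynoate | COC(=O)/C=C\C#C/C(C)=C/[C@@H](O[Si](CC)(CC)CC)CC(=O)CC[C@H](CC=O)C(C)=C
F2 | step 8 | macrocyclic alkynyl hydroxy ester (C15–C11 and C12–C13 bonds formed; CO2Me on C12; OH on C13; C9≡C10 in the 12-membered ring; 1R,6S,7E; mixture at C11/C12/C13) | COC(=O)C1C(O)C[C@H]2CCC(=O)C[C@H](O[Si](CC)(CC)CC)/C=C(\C)C#CC1C2(C)C
F3 | step 8 | macrocyclic alkynyl hydroxy acid (free acid of F2) | OC(=O)C1C(O)C[C@H]2CCC(=O)C[C@H](O[Si](CC)(CC)CC)/C=C(\C)C#CC1C2(C)C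
F0 | step 10 | none | none
F4 | step 11 | ring-opened methyl keto ester (neutral; C18 methyl ester on C12, C10 ketone, C9H2; 1R,6S,7E) | COC(=O)C1=C2C(=O)C/C(C)=C/[C@@H](O[Si](CC)(CC)CC)CC(=C)CC[C@H](CC1)C2(C)C
F5 | step 11 | potassium dionate of 6-O-triethylsilyl-6-O-deacetylcespitularin K | [K+].C=C1CC[C@@H]2CCC3=C(C([O-])=C(C3=O)/C(C)=C/[C@@H](O[Si](CC)(CC)CC)C1)C2(C)C
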